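**Retrosynthetic overview**
1. Target 22 ⇐ dibenzoate acetonide 21 (hydrolysis of the trans-acetonide) ⇐ carbinol 20 (benzoylation at O4).
2. 20 ⇐ iodoalkene aldehyde 18 by forming C4–C5 in a vinylchromium–aldehyde closure. The route rests on the C4 allylic benzoate carbon lying next to the C5=C6 cis-alkene of the cyclohexene (vinyl-metal plus aldehyde retron), on the free trans C2/C3 diol (a D-tartrate-derived dioxolane) and on the C1 quaternary carbinol with its exocyclic C7 oxymethylene, which is set before the ring exists.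
3. 18 ⇐ alkyne 14: Z-iodoalkene from the alkyne (iodination, diimide), then the C4 alcohol to the aldehyde.
4. 14 ⇐ ynone 7: C1 by chelate-controlled addition of a hydroxymethyl-anion equivalent (C7); 7 ⇐ 2,3-O-isopropylidene-D-threitol 1.
5. Ring order: the dioxolane comes with 1; the cyclohexene is the only ring formed (step 12).

Key step: step 12

Remark: 2,3-O-isopropylidene-D-threitol (1), the LiAlH4 reduction product of D-tartrate acetonide, is taken as a catalogue compound; atom labels C1–C7 are those of the target (C1 quaternary carbinol, C2/C3 diol, C4 benzoate carbon, C5=C6, C7 exocyclic CH2O).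

Step 1
Reactants: 1 2,3-O-isopropylidene-D-threitol
Product: 2 [(4R,5R)-5-{[tert-butyl(dimethyl)silyl]oxymethyl}-2,2-dimethyl-1,3-dioxolan-4-yl]methanol
Conditions: NaH (1.0 equiv), THF, 0 °C to rt; TBSCl (1.0 equiv)
Reagents that add atoms: tert-butyldimethylsilyl chloride, CC(C)(C)[Si](C)(C)Cl
Why: Monosilylation of a symmetric diol through its sparingly soluble monosodium alkoxide (Williamson-type O-silylation) should stop at the mono-ether, and the C2 symmetry of 1 makes the two hydroxyls equivalent, so no stereocentre is touched.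

Step 2
Reactants: 2 mono-TBS ether
Product: 3 (4S,5R)-5-{[tert-butyl(dimethyl)silyl]oxymethyl}-2,2-dimethyl-1,3-dioxolane-4-carbaldehyde
Conditions: Dess–Martin periodinane, NaHCO3, CH2Cl2, 0 °C to rt
Reagents that add atoms: none
Why: Dess–Martin oxidation of the primary alcohol is buffered and non-epimerising, and the trans-4,5-disubstituted dioxolane is the more stable arrangement in any case.

Step 3
Reactants: 3 aldehyde; 4 ethynyltrimethylsilane
Product: 6 1-[(4R,5R)-5-{[tert-butyl(dimethyl)silyl]oxymethyl}-2,2-dimethyl-1,3-dioxolan-4-yl]-3-(trimethylsilyl)prop-2-yn-1-ol (both carbinol epimers), via lithium trimethylsilylacetylide 5 (not isolated)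
Conditions: 4, n-BuLi, THF, −78 °C; then 3; aq. NH4Cl
Reagents that add atoms: ethynyltrimethylsilane 4, C#C[Si](C)(C)C
Why: 1,2-Addition of a lithium acetylide to an aldehyde; the carbinol epimers are carried on together because this centre is oxidised in step 4.

Step 4
Reactants: 6 propargylic alcohols
Product: 7 1-[(4S,5R)-5-{[tert-butyl(dimethyl)silyl]oxymethyl}-2,2-dimethyl-1,3-dioxolan-4-yl]-3-(trimethylsilyl)prop-2-yn-1-one
Conditions: Dess–Martin periodinane, NaHCO3, CH2Cl2, rt
Reagents that add atoms: none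
Why: Dess–Martin oxidation of a secondary propargylic alcohol gives the ynone under neutral conditions, and the C-silyl cap stabilises the ynone and disfavours conjugate addition in step 5.

Step 5
Reactants: 7 ynone; 8 (chloromethyl)(isopropoxy)dimethylsilane
Product: 10 (2R)-2-[(4S,5R)-5-{[tert-butyl(dimethyl)silyl]oxymethyl}-2,2-dimethyl-1,3-dioxolan-4-yl]-1-[isopropoxy(dimethyl)silyl]-4-(trimethylsilyl)but-3-yn-2-ol, via silylmethyl Grignard reagent 9 (not isolated)
Conditions: 8, Mg, THF, rt; then 7, MgBr2·OEt2, CH2Cl2, −78 °C; aq. NH4Cl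
Reagents that add atoms: (chloromethyl)(isopropoxy)dimethylsilane 8, CC(C)O[Si](C)(C)CCl
Why: Chelation-controlled Grignard 1,2-addition (Cram cyclic model): magnesium bridges the ketone oxygen and the dioxolane oxygen on C2 (the silyl ether does not chelate and the C3 oxygen cannot reach because of the five-membered acetal), so the silylmethyl nucleophile, the Tamao hydroxymethyl-anion equivalent, should attack the face bearing H-2 rather than C3 and set C1 as in the target; C7 is the nucleophile because the same chelate with an ethynyl nucleophile on a hydroxymethyl ketone would give the C1 epimer.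

Step 6
Reactants: 10 β-hydroxysilane
Product: 12 (2S)-2-[(4S,5R)-5-{[tert-butyl(dimethyl)silyl]oxymethyl}-2,2-dimethyl-1,3-dioxolan-4-yl]but-3-yne-1,2-diol, via C-silyl alkyne diol 11 (not isolated)
Conditions: KF, KHCO3, 30% H2O2, THF/MeOH, rt; then K2CO3, MeOH, rt
Reagents that add atoms: hydrogen peroxide, OO
Why: Tamao oxidation converts the alkoxysilyl C–Si bond into C–OH under fluoride/bicarbonate buffering, which should outpace Peterson elimination of the β-hydroxysilane, and methanolic K2CO3 completes protodesilylation of the alkyne; C1 is not involved.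

Step 7
Reactants: 12 alkyne diol; 13 benzoyl chloride
Product: 14 (2S)-2-[(4S,5R)-5-{[tert-butyl(dimethyl)silyl]oxymethyl}-2,2-dimethyl-1,3-dioxolan-4-yl]-2-hydroxybut-3-yn-1-yl benzoate
Conditions: BzCl (1.1 equiv), pyridine, CH2Cl2, −20 to 0 °C
Reagents that add atoms: benzoyl chloride 13, O=C(Cl)c1ccccc1
Why: Acylation with one equivalent of acid chloride should take the primary C7 hydroxyl and leave the hindered tertiary propargylic hydroxyl free.

Step 8
Reactants: 14 terminal alkyne
Product: 15 (2S)-2-[(4S,5R)-5-{[tert-butyl(dimethyl)silyl]oxymethyl}-2,2-dimethyl-1,3-dioxolan-4-yl]-2-hydroxy-4-iodobut-3-yn-1-yl benzoate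
Conditions: N-iodosuccinimide, AgNO3 (10 mol%), acetone, rt, dark
Reagents that add atoms: N-iodosuccinimide, O=C1CCC(=O)N1I
Why: Silver-catalysed electrophilic iodination of a terminal alkyne via the silver acetylide tolerates the free hydroxyl, ester, silyl ether and acetal.

Step 9
Reactants: 15 iodoalkyne
Product: 16 (2S,3Z)-2-[(4S,5R)-5-{[tert-butyl(dimethyl)silyl]oxymethyl}-2,2-dimethyl-1,3-dioxolan-4-yl]-2-hydroxy-4-iodobut-3-en-1-yl benzoate
Conditions: 2-nitrobenzenesulfonohydrazide, Et3N, THF/i-PrOH, rt
Reagents that add atoms: none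
Why: Diimide released from the sulfonohydrazide adds H2 suprafacially to the 1-iodoalkyne, the known route to (Z)-1-iodoalkenes, and the syn delivery fixes the Z geometry while C–I, benzoate and silyl ether stay intact.

Step 10
Reactants: 16 silyl ether
Product: 17 (2S,3Z)-2-hydroxy-2-[(4S,5R)-5-(hydroxymethyl)-2,2-dimethyl-1,3-dioxolan-4-yl]-4-iodobut-3-en-1-yl benzoate
Conditions: HF·pyridine, pyridine, THF, 0 °C to rt
Reagents that add atoms: none
Why: Buffered fluoride desilylation cleaves the primary TBS ether without acid strong enough to open the unstrained dioxolane or base strong enough to move the benzoate.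

Step 11
Reactants: 17 primary alcohol
Product: 18 (2S,3Z)-2-[(4S,5S)-5-formyl-2,2-dimethyl-1,3-dioxolan-4-yl]-2-hydroxy-4-iodobut-3-en-1-yl benzoate
Conditions: Dess–Martin periodinane, NaHCO3, CH2Cl2, 0 °C to rt; used crude
Reagents that add atoms: none
Why: Dess–Martin oxidation takes only the primary alcohol (the tertiary one cannot be oxidised), and the hydroxy aldehyde should stay open because its lactol would be a five-membered ring trans-fused to the dioxolane.

Step 12
Reactants: 18 Z-iodoalkene aldehyde
Product: 20 (1S,2S,3R,4R)-1-(benzoyloxymethyl)-2,3-O-isopropylidenecyclohex-5-ene-1,2,3,4-tetrol, via vinylchromium dichloride 19 (not isolated)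
Conditions: CrCl2 (10 equiv), NiCl2 (cat.), degassed DMSO/THF, rt, high dilution, slow addition of 18
Reagents that add atoms: none
Why: Zerovalent nickel, formed from NiCl2 and CrCl2, inserts into the C5–I bond with retention of the Z geometry and hands the vinyl group to trivalent chromium, and the resulting vinylchromium 19 adds to the C4 aldehyde, forming C4–C5. The closest known reaction type is the intramolecular Nozaki–Hiyama–Kishi cyclisation of iodoalkene aldehydes to cyclic allylic alcohols. The cyclohexene closes in a 6-exo-trig mode, with the carbonyl oxygen outside the new ring and the C5=C6 bond inside it. The new C4 centre is controlled by the C3 dioxolane oxygen, which the trans ring fusion holds equatorial on the forming half-chair and thus anti to the incoming C5 (a built-in polar Felkin–Anh arrangement); attack with the carbonyl oxygen gauche to C2, C5 passing H-3, should give the 3,4-cis (4R) carbinol. The step needs ring closure over intermolecular coupling, secured by high dilution and by the Z-alkene and trans-dioxolane holding C4 and C5 close, and chemoselectivity, secured because organochromium reagents leave the benzoate alone and tolerate the tertiary hydroxyl. The face selectivity at C4 rests only on the dioxolane bias and is the open point of the step.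

Step 13
Reactants: 20 allylic carbinol; 13 benzoyl chloride
Product: 21 (1S,2S,3R,4R)-4-O-benzoyl-1-(benzoyloxymethyl)-2,3-O-isopropylidenecyclohex-5-ene-1,2,3,4-tetrol
Conditions: BzCl, pyridine, DMAP (cat.), CH2Cl2, 0 °C to rt
Reagents that add atoms: benzoyl chloride 13, O=C(Cl)c1ccccc1
Why: DMAP-catalysed acylation of the secondary allylic C4 hydroxyl breaks only the O–H bond, so C4 keeps its configuration, and the tertiary C1 hydroxyl is too hindered to react.

Step 14
Reactants: 21 dibenzoate acetonide
Product: 22 [(1S,2S,3S,4R)-4-(benzoyloxy)-1,2,3-trihydroxycyclohex-5-en-1-yl]methyl benzoate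
Conditions: TFA/H2O (4:1), CH2Cl2, 0 °C
Reagents that add atoms: none
Why: Acid-catalysed acetal hydrolysis; the strained trans-fused dioxolane should open under mild aqueous acid at 0 °C, where benzoates are not expected to hydrolyse or migrate, and no stereocentre is affected.

**Compound list**
1 | 2,3-O-isopropylidene-D-threitol, [(4R,5R)-2,2-dimethyl-1,3-dioxolane-4,5-diyl]dimethanol | OC[C@H]1OC(C)(C)O[C@@H]1CO | starting material
2 | [(4R,5R)-5-{[tert-butyl(dimethyl)silyl]oxymethyl}-2,2-dimethyl-1,3-dioxolan-4-yl]methanol | OC[C@H]1OC(C)(C)O[C@@H]1CO[Si](C)(C)C(C)(C)C | intermediate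
3 | (4S,5R)-5-{[tert-butyl(dimethyl)silyl]oxymethyl}-2,2-dimethyl-1,3-dioxolane-4-carbaldehyde | O=C[C@H]1OC(C)(C)O[C@@H]1CO[Si](C)(C)C(C)(C)C | intermediate
4 | ethynyltrimethylsilane | C#C[Si](C)(C)C | starting material
5 | lithium trimethylsilylacetylide | [Li]C#C[Si](C)(C)C | intermediate
6 | 1-[(4R,5R)-5-{[tert-butyl(dimethyl)silyl]oxymethyl}-2,2-dimethyl-1,3-dioxolan-4-yl]-3-(trimethylsilyl)prop-2-yn-1-ol, both carbinol epimers | C[Si](C)(C)C#CC(O)[C@H]1OC(C)(C)O[C@@H]1CO[Si](C)(C)C(C)(C)C | intermediate
7 | 1-[(4S,5R)-5-{[tert-butyl(dimethyl)silyl]oxymethyl}-2,2-dimethyl-1,3-dioxolan-4-yl]-3-(trimethylsilyl)prop-2-yn-1-one | C[Si](C)(C)C#CC(=O)[C@H]1OC(C)(C)O[C@@H]1CO[Si](C)(C)C(C)(C)C | intermediate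
8 | (chloromethyl)(isopropoxy)dimethylsilane | CC(C)O[Si](C)(C)CCl | starting material
9 | [(isopropoxydimethylsilyl)methyl]magnesium chloride | CC(C)O[Si](C)(C)C[Mg]Cl | intermediate
10 | (2R)-2-[(4S,5R)-5-{[tert-butyl(dimethyl)silyl]oxymethyl}-2,2-dimethyl-1,3-dioxolan-4-yl]-1-[isopropoxy(dimethyl)silyl]-4-(trimethylsilyl)but-3-yn-2-ol | C[Si](C)(C)C#C[C@](O)(C[Si](C)(C)OC(C)C)[C@H]1OC(C)(C)O[C@@H]1CO[Si](C)(C)C(C)(C)C | intermediate
11 | (2S)-2-[(4S,5R)-5-{[tert-butyl(dimethyl)silyl]oxymethyl}-2,2-dimethyl-1,3-dioxolan-4-yl]-4-(trimethylsilyl)but-3-yne-1,2-diol | C[Si](C)(C)C#C[C@](O)(CO)[C@H]1OC(C)(C)O[C@@H]1CO[Si](C)(C)C(C)(C)C | intermediate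
12 | (2S)-2-[(4S,5R)-5-{[tert-butyl(dimethyl)silyl]oxymethyl}-2,2-dimethyl-1,3-dioxolan-4-yl]but-3-yne-1,2-diol | C#C[C@](O)(CO)[C@H]1OC(C)(C)O[C@@H]1CO[Si](C)(C)C(C)(C)C | intermediate
13 | benzoyl chloride | O=C(Cl)c1ccccc1 | starting material
14 | (2S)-2-[(4S,5R)-5-{[tert-butyl(dimethyl)silyl]oxymethyl}-2,2-dimethyl-1,3-dioxolan-4-yl]-2-hydroxybut-3-yn-1-yl benzoate | C#C[C@](O)(COC(=O)c1ccccc1)[C@H]1OC(C)(C)O[C@@H]1CO[Si](C)(C)C(C)(C)C | intermediate
15 | (2S)-2-[(4S,5R)-5-{[tert-butyl(dimethyl)silyl]oxymethyl}-2,2-dimethyl-1,3-dioxolan-4-yl]-2-hydroxy-4-iodobut-3-yn-1-yl benzoate | IC#C[C@](O)(COC(=O)c1ccccc1)[C@H]1OC(C)(C)O[C@@H]1CO[Si](C)(C)C(C)(C)C | intermediate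
16 | (2S,3Z)-2-[(4S,5R)-5-{[tert-butyl(dimethyl)silyl]oxymethyl}-2,2-dimethyl-1,3-dioxolan-4-yl]-2-hydroxy-4-iodobut-3-en-1-yl benzoate | I/C=C\[C@](O)(COC(=O)c1ccccc1)[C@H]1OC(C)(C)O[C@@H]1CO[Si](C)(C)C(C)(C)C | intermediate
17 | (2S,3Z)-2-hydroxy-2-[(4S,5R)-5-(hydroxymethyl)-2,2-dimethyl-1,3-dioxolan-4-yl]-4-iodobut-3-en-1-yl benzoate | I/C=C\[C@](O)(COC(=O)c1ccccc1)[C@H]1OC(C)(C)O[C@@H]1CO | intermediate
18 | (2S,3Z)-2-[(4S,5S)-5-formyl-2,2-dimethyl-1,3-dioxolan-4-yl]-2-hydroxy-4-iodobut-3-en-1-yl benzoate | I/C=C\[C@](O)(COC(=O)c1ccccc1)[C@H]1OC(C)(C)O[C@@H]1C=O | intermediate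
19 | vinylchromium dichloride derived from 18 (chromium in place of iodine, Z retained) | Cl[Cr](Cl)/C=C\[C@](O)(COC(=O)c1ccccc1)[C@H]1OC(C)(C)O[C@@H]1C=O | intermediate
20 | (1S,2S,3R,4R)-1-(benzoyloxymethyl)-2,3-O-isopropylidenecyclohex-5-ene-1,2,3,4-tetrol | O=C(OC[C@@]1(O)C=C[C@@H](O)[C@H]2OC(C)(C)O[C@H]12)c1ccccc1 | intermediate
21 | (1S,2S,3R,4R)-4-O-benzoyl-1-(benzoyloxymethyl)-2,3-O-isopropylidenecyclohex-5-ene-1,2,3,4-tetrol | O=C(OC[C@@]1(O)C=C[C@@H](OC(=O)c3ccccc3)[C@H]2OC(C)(C)O[C@H]12)c1ccccc1 | intermediate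
22 | [(1S,2S,3S,4R)-4-(benzoyloxy)-1,2,3-trihydroxycyclohex-5-en-1-yl]methyl benzoate | O=C(OC[C@@]1(O)C=C[C@@H](OC(=O)c2ccccc2)[C@@H](O)[C@@H]1O)c1ccccc1 | target

**Step count and risks**
Total step count: 14. Longest linear sequence: 14 steps (1 to 22).

Steps most likely to fail:

1. Step 12. What may go wrong: attack on the other aldehyde face (carbonyl oxygen pseudoequatorial), so that the 3,4-trans carbinol predominates or a mixture forms. Fallback: setting out from 18, the same NiCl2/CrCl2 closure is accepted with the opposite outcome at C4, giving the (4S)-epimer F1. F1 is then esterified with inversion instead of retention, by a Mitsunobu reaction (PPh3, DIAD, benzoic acid, toluene, 0 °C to rt), in which benzoate displaces the oxyphosphonium group at C4 by SN2. This gives 21, where the route is rejoined. If both epimers form, they would be separated and each sent to 21 by its own esterification.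

2. Step 5. What may go wrong: non-chelated Felkin–Anh attack competing with the magnesium chelate, giving poor or reversed face selectivity at C1.

3. Step 9. What may go wrong: over-reduction of the iodoalkene or reductive loss of iodine, and incomplete conversion that leaves mixtures hard to separate. Fallback: setting out from 15, hydroboration with dicyclohexylborane (3 equiv, THF, 0 °C) adds H and B syn across the alkyne with boron on the iodine-bearing C5, the tertiary hydroxyl being taken up as its borinate, to give α-iodoalkenylborane F2. Protonolysis of the alkenyl C–B bond with acetic acid proceeds with retention, and aqueous work-up frees the hydroxyl, giving the (Z)-iodoalkene 16, where the route is rejoined.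

**Further compounds**
F1 | step 12 | (1S,2S,3R,4S)-1-(benzoyloxymethyl)-2,3-O-isopropylidenecyclohex-5-ene-1,2,3,4-tetrol (C4 epimer of 20) | O=C(OC[C@@]1(O)C=C[C@H](O)[C@H]2OC(C)(C)O[C@H]12)c1ccccc1
F2 | step 9 | α-iodoalkenyl(dicyclohexyl)borane from 15 (boron on C5 trans to C1, tertiary oxygen as dicyclohexylborinate) | I/C(B(C1CCCCC1)C1CCCCC1)=C\[C@](OB(C1CCCCC1)C1CCCCC1)(COC(=O)c1ccccc1)[C@H]1OC(C)(C)O[C@@H]1CO[Si](C)(C)C(C)(C)C
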